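**Retrosynthetic overview** (side chain numbered C1 = OCH2 to C8 = lactone C=O)
1. C1–OAr: Mitsunobu etherification of hydrangetin (coumarin rings bought intact) with a lactone-bearing (E)-allylic alcohol.
2. C3–CH3 and C2–C1: syn-methylalumination of a terminal alkyne, then formaldehyde, fixes the E alkene.
3. C4–C5 and the lactone ring (the only ring formed): catalyst-controlled propargylation of a β-hydroxy aldehyde, then lactonisation.
4. C6–C7 and the first stereocentre: amine-catalysed cross-aldol of acetaldehyde with ethyl pyruvate.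

Assumption: hydrangetin (7-hydroxy-8-methoxycoumarin), allenylboronic acid pinacol ester and both organocatalysts are taken as commercially available.

**Step 1**
Reactants: 1 acetaldehyde; 2 ethyl pyruvate
Product: 3 ethyl (2R)-2-hydroxy-2-methyl-4-oxobutanoate
Conditions: (S)-α,α-bis[3,5-bis(trifluoromethyl)phenyl]-2-pyrrolidinemethanol (20 mol%), 1 (5 equiv), DMF, 4 °C, 48 h
Reagents that add atoms: none
Why: Proposed new method: enamine cross-aldol of acetaldehyde onto an enolisable alkyl pyruvate, an acceptor class not shown for this catalysis; the hindered secondary amine condenses with acetaldehyde rather than with the ketone, the catalyst hydroxyl hydrogen-bonds the keto oxygen, the ester sits anti to the enamine (the place the amide carbonyl takes with isatins) and the enamine adds to the Re face of the ketone, giving 2R; the closest known reaction type is the diarylprolinol-catalysed cross-aldol of acetaldehyde with isatins and other activated carbonyl acceptors.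

**Step 2**
Reactants: 3 ethyl (2R)-2-hydroxy-2-methyl-4-oxobutanoate; 4 allenylboronic acid pinacol ester
Product: 7 (3R,5S)-3-hydroxy-3-methyl-5-(prop-2-yn-1-yl)oxolan-2-one, via O-boryl adduct 5 (not isolated), via dihydroxy ester 6 (not isolated)
Conditions: (S)-3,3′-bis(2,4,6-triisopropylphenyl)-1,1′-binaphthyl-2,2′-diyl hydrogen phosphate [(S)-TRIP] (10 mol%), 4 Å MS, toluene, −20 °C; then H2O, p-TsOH·H2O (10 mol%), 40 °C
Reagents that add atoms: none
Why: Chiral phosphoric acid-catalysed allenylboration (SE2′ propargylation) through a closed six-membered transition state in which (S)-TRIP binds the boronate oxygen and the formyl hydrogen and exposes the Si face of the aldehyde, so C5 is set S by catalyst control, after which acid cleaves the borate and closes the γ-lactone with loss of ethanol.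

**Step 3**
Reactants: 7 (3R,5S)-3-hydroxy-3-methyl-5-(prop-2-yn-1-yl)oxolan-2-one
Product: 9 (3R,5S)-3-hydroxy-5-[(2E)-4-hydroxy-2-methylbut-2-en-1-yl]-3-methyloxolan-2-one, via alkenylalane 8 (not isolated)
Conditions: Me3Al (4 equiv), Cp2ZrCl2 (25 mol%), H2O (1 equiv), CH2Cl2, −20 °C; then (CH2O)n, −20 °C to rt; aq. potassium sodium tartrate
Reagents that add atoms: trimethylaluminium C[Al](C)C; paraformaldehyde (reacts as formaldehyde) C=O
Why: Negishi zirconium-catalysed carboalumination adds methyl and aluminium syn across the terminal alkyne with methyl on the internal carbon, and hydroxymethylation of the alkenyl–aluminium bond with retention puts C1 cis to the methyl, which is the E alkene; the tertiary hydroxyl is masked in the flask as its aluminium alkoxide and the lactone is expected to survive at −20 °C.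

**Step 4**
Reactants: 9 (3R,5S)-3-hydroxy-5-[(2E)-4-hydroxy-2-methylbut-2-en-1-yl]-3-methyloxolan-2-one; 10 hydrangetin (7-hydroxy-8-methoxy-2H-chromen-2-one)
Product: 11 7-{[(2E)-4-[(2S,4R)-4-hydroxy-4-methyl-5-oxooxolan-2-yl]-3-methylbut-2-en-1-yl]oxy}-8-methoxy-2H-chromen-2-one (CNP0356189.1)
Conditions: PPh3, diisopropyl azodicarboxylate, THF, 0 °C to rt
Reagents that add atoms: none
Why: Mitsunobu etherification, in which the acidic coumarin phenol displaces the oxyphosphonium of the primary allylic alcohol by SN2 at C1, leaving the E alkene, the unreactive tertiary alcohol and both stereocentres untouched.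

**Compound list**
1 | acetaldehyde | CC=O | starting material
2 | ethyl pyruvate (ethyl 2-oxopropanoate) | CCOC(=O)C(C)=O | starting material
3 | ethyl (2R)-2-hydroxy-2-methyl-4-oxobutanoate | CCOC(=O)[C@](C)(O)CC=O | intermediate
4 | allenylboronic acid pinacol ester (4,4,5,5-tetramethyl-2-(propa-1,2-dien-1-yl)-1,3,2-dioxaborolane) | C=C=CB1OC(C)(C)C(C)(C)O1 | starting material
5 | ethyl (2R,4S)-2-hydroxy-2-methyl-4-[(4,4,5,5-tetramethyl-1,3,2-dioxaborolan-2-yl)oxy]hept-6-ynoate | CCOC(=O)[C@](C)(O)C[C@@H](OB1OC(C)(C)C(C)(C)O1)CC#C | intermediate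
6 | ethyl (2R,4S)-2,4-dihydroxy-2-methylhept-6-ynoate | CCOC(=O)[C@](C)(O)C[C@@H](O)CC#C | intermediate
7 | (3R,5S)-3-hydroxy-3-methyl-5-(prop-2-yn-1-yl)oxolan-2-one | C#CC[C@H]1C[C@@](C)(O)C(=O)O1 | intermediate
8 | [(1E)-3-{(2S,4R)-4-[(dimethylalumanyl)oxy]-4-methyl-5-oxooxolan-2-yl}-2-methylprop-1-en-1-yl]dimethylalumane | C[Al](C)/C=C(\C)C[C@H]1C[C@@](C)(O[Al](C)C)C(=O)O1 | intermediate
9 | (3R,5S)-3-hydroxy-5-[(2E)-4-hydroxy-2-methylbut-2-en-1-yl]-3-methyloxolan-2-one | OC/C=C(\C)C[C@H]1C[C@@](C)(O)C(=O)O1 | intermediate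
10 | hydrangetin (7-hydroxy-8-methoxy-2H-chromen-2-one) | COc1c(O)ccc2ccc(=O)oc12 | starting material
11 | 7-{[(2E)-4-[(2S,4R)-4-hydroxy-4-methyl-5-oxooxolan-2-yl]-3-methylbut-2-en-1-yl]oxy}-8-methoxy-2H-chromen-2-one | COc1c(OC/C=C(\C)C[C@H]2C[C@@](C)(O)C(=O)O2)ccc2ccc(=O)oc12 | target

**Total step count:** 4. **Longest linear sequence:** 4 (1/2 → 3 → 7 → 9 → 11).

Because C7 and C5 are set by two independent catalysts and the cis/trans lactones 7 are separable, the minor enantiomer of 7 arises only when both steps err, so the enantiomeric purity of 7 should exceed that of either step.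

**Steps most likely to fail**

Step 1 (the new step). The risks are pyruvate self-aldol through its own enamine, acetaldehyde self-condensation, dehydration or retro-aldol of 3, and an unproven facial sense. The fallback uses known chemistry, sets out from 2 and comes back at 3. A copper bis(oxazoline)-catalysed Mukaiyama aldol of 2 with 1-(ethylsulfanyl)-1-(trimethylsilyloxy)ethene, using [Cu(t-Bu-box)](OTf)2 with the ligand antipode chosen for the 2R adduct (THF, −78 °C), gives ethyl (2R)-4-(ethylsulfanyl)-2-methyl-4-oxo-2-[(trimethylsilyl)oxy]butanoate F1. Treatment with 1 M HCl frees ethyl (2R)-4-(ethylsulfanyl)-2-hydroxy-2-methyl-4-oxobutanoate F2. Fukuyama reduction of the thioester (Et3SiH, palladium on carbon (Pd/C), acetone) then gives aldehyde 3.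

Step 2. The free tertiary hydroxyl and ester of 3 may bind the phosphoric acid or the boronate and erode catalyst control, and α-unbranched aliphatic aldehydes give the lowest selectivities in this reaction class. The fallback gives up catalyst control at C5, sets out from 3 and comes back at 7. Zinc-mediated Barbier propargylation (propargyl bromide, Zn, THF/aq. NH4Cl) gives 6 together with its C4 epimer, ethyl (2R,4R)-2,4-dihydroxy-2-methylhept-6-ynoate F3. Lactonisation (p-TsOH, toluene, 40 °C) converts the pair into 7 and (3R,5R)-3-hydroxy-3-methyl-5-(prop-2-yn-1-yl)oxolan-2-one F4, which are diastereomers and are separated by chromatography; F4 is discarded.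

Step 3. Me3Al may attack the lactone, which is activated by the neighbouring aluminium alkoxide, and direct hydroxymethylation of an alkenylalane is often only moderate in yield. The fallback avoids the alkyne and brings in C1–C4 with the alkene already in place; it sets out from 3 and comes back at 9, replacing steps 2 and 3. 3-Methylbut-2-enal is silylated (TBSOTf, Et3N) to tert-butyl(dimethyl){[(1E)-3-methylbuta-1,3-dien-1-yl]oxy}silane F5. A BF3·OEt2-promoted vinylogous Mukaiyama aldol of F5 with 3 (CH2Cl2, −78 °C, desilylating work-up) gives ethyl (2R,4S,6E)-2,4-dihydroxy-2,6-dimethyl-8-oxooct-6-enoate F6 and its epimer ethyl (2R,4R,6E)-2,4-dihydroxy-2,6-dimethyl-8-oxooct-6-enoate F7. Lactonisation (p-TsOH) gives (2E)-4-[(2S,4R)-4-hydroxy-4-methyl-5-oxooxolan-2-yl]-3-methylbut-2-enal F8 and (2E)-4-[(2R,4R)-4-hydroxy-4-methyl-5-oxooxolan-2-yl]-3-methylbut-2-enal F9, separated by chromatography. Luche reduction of F8 (NaBH4, CeCl3·7H2O, MeOH, 0 °C) gives 9.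

**Further compounds**
F1 | step 1 | ethyl (2R)-4-(ethylsulfanyl)-2-methyl-4-oxo-2-[(trimethylsilyl)oxy]butanoate | CCOC(=O)[C@](C)(O[Si](C)(C)C)CC(=O)SCC
F2 | step 1 | ethyl (2R)-4-(ethylsulfanyl)-2-hydroxy-2-methyl-4-oxobutanoate | CCOC(=O)[C@](C)(O)CC(=O)SCC
F3 | step 2 | ethyl (2R,4R)-2,4-dihydroxy-2-methylhept-6-ynoate | CCOC(=O)[C@](C)(O)C[C@H](O)CC#C
F4 | step 2 | (3R,5R)-3-hydroxy-3-methyl-5-(prop-2-yn-1-yl)oxolan-2-one | C#CC[C@@H]1C[C@@](C)(O)C(=O)O1
F5 | step 3 | tert-butyl(dimethyl){[(1E)-3-methylbuta-1,3-dien-1-yl]oxy}silane | C=C(C)/C=C/O[Si](C)(C)C(C)(C)C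
F6 | step 3 | ethyl (2R,4S,6E)-2,4-dihydroxy-2,6-dimethyl-8-oxooct-6-enoate | CCOC(=O)[C@](C)(O)C[C@@H](O)C/C(C)=C/C=O
F7 | step 3 | ethyl (2R,4R,6E)-2,4-dihydroxy-2,6-dimethyl-8-oxooct-6-enoate | CCOC(=O)[C@](C)(O)C[C@H](O)C/C(C)=C/C=O
F8 | step 3 | (2E)-4-[(2S,4R)-4-hydroxy-4-methyl-5-oxooxolan-2-yl]-3-methylbut-2-enal | O=C/C=C(\C)C[C@H]1C[C@@](C)(O)C(=O)O1
F9 | step 3 | (2E)-4-[(2R,4R)-4-hydroxy-4-methyl-5-oxooxolan-2-yl]-3-methylbut-2-enal | O=C/C=C(\C)C[C@@H]1C[C@@](C)(O)C(=O)O1
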